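The route rests on cutting O1–C2 in ring C of the upper flavan: its anti O1–C2/C3–OH array is read as the opened form of an oxiranium ion spanning C2 and C3. The precursor is an erythro 2-(α-hydroxybenzyl)-2,3-dihydrobenzofuran, made by 5-exo opening of a Shi epoxide. In the key step, trifluoroacetylation ionises the benzylic carbinol, the ring oxygen shifts from C3 to C2 through the oxiranium and trifluoroacetate returns at C3, so the five-membered ring grows into ring C with both stereocentres set by double inversion. The ring B bromide is then joined to C8 of 8-bromocatechin by borylation and Suzuki coupling, and hydrogenolysis ends the route.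

Key step: step 7

Remark: the C6'–C8 biaryl axis carries no stereodescriptor in the target; it is treated as not configurationally fixed, so no axial control is planned.

Step 1
Reactants: 1 3,4-bis(benzyloxy)benzaldehyde
Product: 2 4,5-bis(benzyloxy)-2-bromobenzaldehyde
Conditions: Br2, NaOAc, AcOH, rt
Reagents that add atoms: bromine, BrBr
Why: Electrophilic aromatic bromination should go para to the 3-benzyloxy group and ortho to the formyl group, the position that veratraldehyde-type rings brominate.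

Step 2
Reactants: 2 4,5-bis(benzyloxy)-2-bromobenzaldehyde
Product: 3 rac-1-[4,5-bis(benzyloxy)-2-bromophenyl]prop-2-en-1-ol
Conditions: vinylmagnesium bromide, THF, −78 → 0 °C; then H2O
Reagents that add atoms: vinylmagnesium bromide, C=C[Mg]Br
Why: Grignard 1,2-addition to the aldehyde leaves the aryl bromide untouched at low temperature and gives a racemic carbinol whose stereocentre is erased in step 3.

Step 3
Reactants: 3 rac-1-[4,5-bis(benzyloxy)-2-bromophenyl]prop-2-en-1-ol; 4 3,5-bis(benzyloxy)phenol (in excess)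
Product: 5 3,5-bis(benzyloxy)-2-[(E)-3-(4,5-bis(benzyloxy)-2-bromophenyl)prop-2-en-1-yl]phenol
Conditions: H2SO4 on SiO2 (cat.), CH2Cl2, rt
Reagents that add atoms: none
Why: In this Friedel–Crafts allylation, acid ionises 3 to a 4-benzyloxy-stabilised 1-arylallyl cation that the phenol attacks through its carbon ortho to OH at the unhindered allyl terminus, which gives the conjugated E-alkene.

Step 4
Reactants: 5 3,5-bis(benzyloxy)-2-[(E)-3-(4,5-bis(benzyloxy)-2-bromophenyl)prop-2-en-1-yl]phenol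
Product: 6 tert-butyldimethylsilyl ether of 5
Conditions: TBSCl, imidazole, DMF, rt
Reagents that add atoms: tert-butyldimethylsilyl chloride, CC(C)(C)[Si](C)(C)Cl
Why: Standard phenol silylation masks the oxidisable phenol for the epoxidation and keeps it from opening the epoxide before it is wanted.

Step 5
Reactants: 6 tert-butyldimethylsilyl ether of 5
Product: 7 (2S,3S)-epoxide of 6 (2-arylmethyl-3-aryl-oxirane)
Conditions: L-fructose-derived Shi ketone (ent-Shi ketone, 30 mol %), KHSO5 (as 2KHSO5·KHSO4·K2SO4), K2CO3, Bu4NHSO4, MeCN–CH2(OMe)2–aq. Na2B4O7 buffer (pH 10.5), 0 °C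
Reagents that add atoms: potassium peroxymonosulfate KHSO5, [K+].[O-]S(=O)(=O)OO
Why: In the Shi asymmetric epoxidation the chiral dioxirane delivers oxygen to one face of the E-alkene through a spiro transition state, which with the L-series ketone should set both oxirane carbons as S, and the basic buffer spares the acid-labile aryl epoxide.

Step 6
Reactants: 7 (2S,3S)-epoxide of 6
Product: 9 (S)-[4,5-bis(benzyloxy)-2-bromophenyl][(2R)-4,6-bis(benzyloxy)-2,3-dihydrobenzofuran-2-yl]methanol, via epoxy phenoxide 8 (not isolated)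
Conditions: Bu4NF, THF, 0 °C → rt; then H2O
Reagents that add atoms: none
Why: Fluoride frees the phenoxide, which should open the epoxide by 5-exo-tet SN2 attack at the non-benzylic carbon with inversion (benzylic 6-endo opening lacks acid assistance under basic aprotic conditions), giving the erythro carbinol with the benzylic centre untouched.

Step 7
Reactants: 9 (S)-[4,5-bis(benzyloxy)-2-bromophenyl][(2R)-4,6-bis(benzyloxy)-2,3-dihydrobenzofuran-2-yl]methanol
Product: 12 (2R,3S)-5,7-bis(benzyloxy)-2-[4,5-bis(benzyloxy)-2-bromophenyl]chroman-3-ol, via benzylic trifluoroacetate 10 (not isolated), via flavan-3-yl trifluoroacetate 11 (not isolated)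
Conditions: (CF3CO)2O (1.2 equiv), 2,6-lutidine, CH2Cl2, −40 → 40 °C; then MeOH, Et3N, rt
Reagents that add atoms: trifluoroacetic anhydride, O=C(OC(=O)C(F)(F)F)C(F)(F)F
Why: O-Trifluoroacetylation turns the benzylic hydroxyl of 9 into a nucleofuge that the 4-benzyloxyaryl group makes ionisable; the dihydrobenzofuran oxygen, antiperiplanar to it in the erythro isomer, displaces it from the rear (3-exo-tet) to give a trans aryl-bridged oxiranium ion, and trifluoroacetate reopens this ion at the non-benzylic carbon, so the C–O bond of the five-membered ring is exchanged for the O1–C2 bond of six-membered ring C (net 1,2-oxygen shift, ring enlargement by cleavage of the inner bond of the bicyclic onium ion). The closest known reaction type is the anchimerically assisted expansion of 2-(α-sulfonyloxyalkyl)tetrahydrofurans to tetrahydropyrans through oxiranium ions, together with its nitrogen analogue, the trifluoroacetic-anhydride-induced prolinol to 3-hydroxypiperidine expansion; the same aryloxiranium manifold operates in the chroman/dihydrobenzofuran series. Both new stereocentres arise by inversion: C2 (R) from the (S)-carbinol carbon when O1 enters, and C3 (S) from the (R)-configured dihydrobenzofuran C2 when trifluoroacetate enters, so the erythro precursor maps onto the 2,3-trans flavan. The step needs attack at the non-benzylic terminus of the oxiranium: return at the benzylic carbon only regenerates labile ester 10, which re-ionises, whereas the secondary non-benzylic ester 11 does not, so material should drain to the six-membered ring under thermodynamic control. The ortho bromine and the absence of a strong base disfavour a free planar cation and proton loss to a 2-benzylbenzofuran, and methanol with Et3N finally cleaves the trifluoroacetate in the same flask.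

Step 8
Reactants: 13 (+)-catechin
Product: 14 5,7,3',4'-tetra-O-benzyl-(+)-catechin
Conditions: BnBr, K2CO3, DMF, 0 °C → rt
Reagents that add atoms: benzyl bromide, BrCc1ccccc1
Why: Williamson etherification with K2CO3 alkylates the four phenols but not the aliphatic 3-hydroxyl, and the two stereocentres are not touched.

Step 9
Reactants: 14 5,7,3',4'-tetra-O-benzyl-(+)-catechin
Product: 15 8-bromo-5,7,3',4'-tetra-O-benzyl-(+)-catechin
Conditions: NBS, CH2Cl2, −78 → 0 °C
Reagents that add atoms: N-bromosuccinimide, O=C1CCC(=O)N1Br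
Why: Electrophilic bromination of the phloroglucinol-type ring A of 5,7-di-O-benzyl flavan-3-ols goes selectively to C8.

Step 10
Reactants: 12 (2R,3S)-5,7-bis(benzyloxy)-2-[4,5-bis(benzyloxy)-2-bromophenyl]chroman-3-ol; 15 8-bromo-5,7,3',4'-tetra-O-benzyl-(+)-catechin
Product: 17 octa-O-benzyl catechin-(6'→8)-catechin, via pinacol boronate 16 (not isolated)
Conditions: B2pin2, KOAc, Pd(OAc)2 (5 mol %), XPhos, dioxane, 100 °C; then 15, aq. K3PO4, 100 °C
Reagents that add atoms: none
Why: Miyaura borylation puts boron on the mono-ortho-substituted ring B partner (a 2,6-dialkoxyarylboron reagent at C8 would protodeboronate), and the bulky biarylphosphine lets zerovalent palladium insert into the hindered electron-rich C8–Br bond for the Suzuki–Miyaura coupling, which touches no stereocentre.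

Step 11
Reactants: 17 octa-O-benzyl catechin-(6'→8)-catechin
Product: 18 catechin-(6'→8)-catechin (CNP0353739.1)
Conditions: H2 (1 atm), Pd(OH)2/C, THF–MeOH, rt
Reagents that add atoms: none
Why: Hydrogenolysis should remove all eight phenolic benzyl ethers under neutral conditions that leave the flavan C2–O bonds, the biaryl and the four stereocentres intact.

Compound list
1 | 3,4-bis(benzyloxy)benzaldehyde | O=Cc1ccc(OCc2ccccc2)c(OCc2ccccc2)c1 | starting material
2 | 4,5-bis(benzyloxy)-2-bromobenzaldehyde | O=Cc1cc(OCc2ccccc2)c(OCc2ccccc2)cc1Br | intermediate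
3 | rac-1-[4,5-bis(benzyloxy)-2-bromophenyl]prop-2-en-1-ol | C=CC(O)c1cc(OCc2ccccc2)c(OCc2ccccc2)cc1Br | intermediate
4 | 3,5-bis(benzyloxy)phenol | Oc1cc(OCc2ccccc2)cc(OCc2ccccc2)c1 | starting material
5 | 3,5-bis(benzyloxy)-2-[(E)-3-(4,5-bis(benzyloxy)-2-bromophenyl)prop-2-en-1-yl]phenol | Oc1cc(OCc2ccccc2)cc(OCc2ccccc2)c1C/C=C/c1cc(OCc2ccccc2)c(OCc2ccccc2)cc1Br | intermediate
6 | tert-butyldimethylsilyl ether of 5 | CC(C)(C)[Si](C)(C)Oc1cc(OCc2ccccc2)cc(OCc2ccccc2)c1C/C=C/c1cc(OCc2ccccc2)c(OCc2ccccc2)cc1Br | intermediate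
7 | tert-butyl{3,5-bis(benzyloxy)-2-[((2S,3S)-3-(4,5-bis(benzyloxy)-2-bromophenyl)oxiran-2-yl)methyl]phenoxy}dimethylsilane | CC(C)(C)[Si](C)(C)Oc1cc(OCc2ccccc2)cc(OCc2ccccc2)c1C[C@@H]1O[C@H]1c1cc(OCc2ccccc2)c(OCc2ccccc2)cc1Br | intermediate
8 | 3,5-bis(benzyloxy)-2-[((2S,3S)-3-(4,5-bis(benzyloxy)-2-bromophenyl)oxiran-2-yl)methyl]phenol, present as its tetrabutylammonium phenoxide | Oc1cc(OCc2ccccc2)cc(OCc2ccccc2)c1C[C@@H]1O[C@H]1c1cc(OCc2ccccc2)c(OCc2ccccc2)cc1Br | intermediate
9 | (S)-[4,5-bis(benzyloxy)-2-bromophenyl][(2R)-4,6-bis(benzyloxy)-2,3-dihydrobenzofuran-2-yl]methanol | O[C@H]([C@H]1Cc2c(OCc3ccccc3)cc(OCc3ccccc3)cc2O1)c1cc(OCc2ccccc2)c(OCc2ccccc2)cc1Br | intermediate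
10 | (S)-[4,5-bis(benzyloxy)-2-bromophenyl][(2R)-4,6-bis(benzyloxy)-2,3-dihydrobenzofuran-2-yl]methyl trifluoroacetate | O=C(O[C@H]([C@H]1Cc2c(OCc3ccccc3)cc(OCc3ccccc3)cc2O1)c1cc(OCc2ccccc2)c(OCc2ccccc2)cc1Br)C(F)(F)F | intermediate
11 | (2R,3S)-5,7-bis(benzyloxy)-2-[4,5-bis(benzyloxy)-2-bromophenyl]chroman-3-yl trifluoroacetate | c1ccccc1COc1cc(OCc3ccccc3)c2c(c1)O[C@H](c1cc(OCc3ccccc3)c(OCc3ccccc3)cc1Br)[C@@H](OC(=O)C(F)(F)F)C2 | intermediate
12 | (2R,3S)-5,7-bis(benzyloxy)-2-[4,5-bis(benzyloxy)-2-bromophenyl]chroman-3-ol (6'-bromo-5,7,3',4'-tetra-O-benzylcatechin) | c1ccccc1COc1cc(OCc3ccccc3)c2c(c1)O[C@H](c1cc(OCc3ccccc3)c(OCc3ccccc3)cc1Br)[C@@H](O)C2 | intermediate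
13 | (+)-catechin, (2R,3S)-2-(3,4-dihydroxyphenyl)chroman-3,5,7-triol | Oc1cc(O)c2c(c1)O[C@H](c1ccc(O)c(O)c1)[C@@H](O)C2 | starting material
14 | 5,7,3',4'-tetra-O-benzyl-(+)-catechin | c1ccccc1COc1cc(OCc3ccccc3)c2c(c1)O[C@H](c1ccc(OCc3ccccc3)c(OCc3ccccc3)c1)[C@@H](O)C2 | intermediate
15 | 8-bromo-5,7,3',4'-tetra-O-benzyl-(+)-catechin | c1ccccc1COc1cc(OCc3ccccc3)c2c(c1Br)O[C@H](c1ccc(OCc3ccccc3)c(OCc3ccccc3)c1)[C@@H](O)C2 | intermediate
16 | (2R,3S)-5,7-bis(benzyloxy)-2-[4,5-bis(benzyloxy)-2-(4,4,5,5-tetramethyl-1,3,2-dioxaborolan-2-yl)phenyl]chroman-3-ol | c1ccccc1COc1cc(OCc3ccccc3)c2c(c1)O[C@H](c1cc(OCc3ccccc3)c(OCc3ccccc3)cc1B1OC(C)(C)C(C)(C)O1)[C@@H](O)C2 | intermediate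
17 | (2R,3S)-5,7-bis(benzyloxy)-8-{4,5-bis(benzyloxy)-2-[(2R,3S)-5,7-bis(benzyloxy)-3-hydroxychroman-2-yl]phenyl}-2-[3,4-bis(benzyloxy)phenyl]chroman-3-ol | c1ccccc1COc1cc(OCc4ccccc4)c2c(c1)O[C@H](c1cc(OCc4ccccc4)c(OCc4ccccc4)cc1-c1c(OCc4ccccc4)cc(OCc4ccccc4)c3c1O[C@H](c1ccc(OCc4ccccc4)c(OCc4ccccc4)c1)[C@@H](O)C3)[C@@H](O)C2 | intermediate
18 | (2R,3S)-2-(3,4-dihydroxyphenyl)-8-{4,5-dihydroxy-2-[(2R,3S)-3,5,7-trihydroxychroman-2-yl]phenyl}chroman-3,5,7-triol | Oc1cc(O)c2c(c1)O[C@H](c1cc(O)c(O)cc1-c1c(O)cc(O)c3c1O[C@H](c1ccc(O)c(O)c1)[C@@H](O)C3)[C@@H](O)C2 | target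

Total step count: 11.
Longest linear sequence: 9 steps (steps 1 to 7, then 10 and 11); steps 8 and 9 form the second branch.

Steps most likely to fail

Step 7. The ionisation may run through a free benzylic cation instead of the bridged oxiranium, with loss of configuration at C2. The cation may also lose a proton and aromatise to a 2-benzylbenzofuran, or the electron-rich ring A may be C-trifluoroacetylated. The fallback sets out from 9 and comes back at 12. It separates activation from rearrangement and runs the rearrangement without amine base in a large excess of nucleophile. Compound 9 is acetylated (Ac2O, pyridine, DMAP, CH2Cl2) to the isolable (S)-[4,5-bis(benzyloxy)-2-bromophenyl][(2R)-4,6-bis(benzyloxy)-2,3-dihydrobenzofuran-2-yl]methyl acetate F1. Heating F1 with Zn(OAc)2 in AcOH at 60 °C, the buffered acetolysis used for tetrahydrofuran-to-tetrahydropyran expansions, should equilibrate it through the same oxiranium to the ring-expanded (2R,3S)-5,7-bis(benzyloxy)-2-[4,5-bis(benzyloxy)-2-bromophenyl]chroman-3-yl acetate F2. K2CO3 in MeOH then cleaves the acetate and returns 12.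

Step 10. Oxidative addition and transmetalation at the doubly ortho-oxygenated C8 bromide may be slow, so that protodeboronation or homocoupling of the boronate wins. The fallback sets out from 12 and 15 and comes back at 18. It replaces the boron nucleophile with a zinc nucleophile on the lower unit. Both 3-hydroxyls are benzylated (NaH, BnBr, DMF) to give 8-bromo-3,5,7,3',4'-penta-O-benzylcatechin F3 from 15 and 6'-bromo-3,5,7,3',4'-penta-O-benzylcatechin F4 from 12. Bromine–lithium exchange on F3 (n-BuLi, THF, −78 °C) gives the 8-lithio penta-O-benzylcatechin F5, which ZnCl2 converts into the 8-(chlorozincio) penta-O-benzylcatechin F6. Negishi coupling of F6 with F4 (Pd(OAc)2, RuPhos, THF, 60 °C) should give the deca-O-benzyl catechin-(6'→8)-catechin F7. Hydrogenolysis under the conditions of step 11 converts F7 into 18.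

Step 3. The phenol may be attacked at C4 between the two benzyloxy groups, O-allylated or allylated twice, and the acid may cyclise 5 to a flavan. The fallback sets out from 4 and 2 and comes back at 5. It replaces the cationic C-allylation with a sigmatropic shift and an olefin metathesis. Compound 4 is O-allylated (allyl bromide, K2CO3, acetone) to 1-(allyloxy)-3,5-bis(benzyloxy)benzene F8. Claisen rearrangement (N,N-diethylaniline, 190 °C), with two equivalent ortho positions, gives 2-allyl-3,5-bis(benzyloxy)phenol F9. Wittig methylenation of 2 (Ph3PCH3Br, KOtBu, THF) gives 1,2-bis(benzyloxy)-4-bromo-5-vinylbenzene F10. Cross-metathesis of F9 with an excess of F10 (second-generation Grubbs catalyst RuCl2(=CHPh)(PCy3)(H2IMes), CH2Cl2, 40 °C) should give the E-alkene 5.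

Further compounds
F1 | step 7 | (S)-[4,5-bis(benzyloxy)-2-bromophenyl][(2R)-4,6-bis(benzyloxy)-2,3-dihydrobenzofuran-2-yl]methyl acetate | CC(=O)O[C@H]([C@H]1Cc2c(OCc3ccccc3)cc(OCc3ccccc3)cc2O1)c1cc(OCc2ccccc2)c(OCc2ccccc2)cc1Br
F2 | step 7 | (2R,3S)-5,7-bis(benzyloxy)-2-[4,5-bis(benzyloxy)-2-bromophenyl]chroman-3-yl acetate | c1ccccc1COc1cc(OCc3ccccc3)c2c(c1)O[C@H](c1cc(OCc3ccccc3)c(OCc3ccccc3)cc1Br)[C@@H](OC(C)=O)C2
F3 | step 10 | 8-bromo-3,5,7,3',4'-penta-O-benzylcatechin | c1ccccc1COc1cc(OCc3ccccc3)c2c(c1Br)O[C@H](c1ccc(OCc3ccccc3)c(OCc3ccccc3)c1)[C@@H](OCc1ccccc1)C2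
F4 | step 10 | 6'-bromo-3,5,7,3',4'-penta-O-benzylcatechin | c1ccccc1COc1cc(OCc3ccccc3)c2c(c1)O[C@H](c1cc(OCc3ccccc3)c(OCc3ccccc3)cc1Br)[C@@H](OCc1ccccc1)C2
F5 | step 10 | 8-lithio-3,5,7,3',4'-penta-O-benzylcatechin | c1ccccc1COc1cc(OCc3ccccc3)c2c(c1[Li])O[C@H](c1ccc(OCc3ccccc3)c(OCc3ccccc3)c1)[C@@H](OCc1ccccc1)C2
F6 | step 10 | 8-(chlorozincio)-3,5,7,3',4'-penta-O-benzylcatechin | c1ccccc1COc1cc(OCc3ccccc3)c2c(c1[Zn]Cl)O[C@H](c1ccc(OCc3ccccc3)c(OCc3ccccc3)c1)[C@@H](OCc1ccccc1)C2
F7 | step 10 | deca-O-benzyl catechin-(6'→8)-catechin | c1ccccc1COc1cc(OCc4ccccc4)c2c(c1)O[C@H](c1cc(OCc4ccccc4)c(OCc4ccccc4)cc1-c1c(OCc4ccccc4)cc(OCc4ccccc4)c3c1O[C@H](c1ccc(OCc4ccccc4)c(OCc4ccccc4)c1)[C@@H](OCc1ccccc1)C3)[C@@H](OCc1ccccc1)C2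
F8 | step 3 | 1-(allyloxy)-3,5-bis(benzyloxy)benzene | C=CCOc1cc(OCc2ccccc2)cc(OCc2ccccc2)c1
F9 | step 3 | 2-allyl-3,5-bis(benzyloxy)phenol | Oc1cc(OCc2ccccc2)cc(OCc2ccccc2)c1CC=C
F10 | step 3 | 1,2-bis(benzyloxy)-4-bromo-5-vinylbenzene | C=Cc1cc(OCc2ccccc2)c(OCc2ccccc2)cc1Br
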